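Readings and results were generated by integration from invented constants; scatter was added.

A reading at 4.0 h in this flask falls after the earlier runs have gone flat: maple has Qh at 19.7% at 1.33 h and 21.2% at 4.00 h. What has to be foretold is therefore a split between two products, and not a rate.

| flask | Qa | Qc | Qd | Qg | remark | time |
|---|---|---|---|---|---|---|
| maple | 0.031 M | 0.87 equiv | 1.8 equiv | 1.55 mM | run made earlier |  |
| larch | 0.031 M | 2 equiv | 1.8 equiv | 1.55 mM | run made earlier |  |
| flask | 0.031 M | 1.30 equiv | 1.80 equiv | 1.55 mM |  | 4.0 h |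

| run | time / h | Qj / % | Qh / % |
|---|---|---|---|
| maple | 0.667 | 19.5 | 17.3 |
| maple | 1.33 | 18.8 | 19.7 |
| maple | 2.00 | 16.8 | 19.4 |
| maple | 2.50 | 18.7 | 20.0 |
| maple | 3.00 | 19.0 | 18.9 |
| maple | 4.00 | 20.1 | 21.2 |
| larch | 0.333 | 11.6 | 31.9 |
| larch | 0.500 | 14.9 | 33.9 |
| larch | 0.833 | 13.5 | 36.9 |
| larch | 1.33 | 13.4 | 37.6 |
| larch | 2.50 | 16.0 | 38.1 |
| larch | 4.00 | 14.0 | 38.2 |

(each reading ± 1 percentage point)

- share of Qj in Qj plus Qh at 80 s
- share of Qj in Qj plus Qh at 15 min
- share of Qj in Qj plus Qh at 4.0 h
- which of Qj and Qh there is more of at 4.0 h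

The bench rule says that two reagents competing for one substrate divide it by their charges, so Qh over Qj is a constant times [Qc]/[Qd]. But charges stand for concentrations as long as little of them is used, and the readings of maple at 4.00 h put 24.4% of its Qc as spent against 11.2% of its Qd, counting one Qc per Qh and one Qd per Qj.

The reckoning here therefore works with fractions left. If each product takes its reagent at first order, ln(fraction of Qc left) over ln(fraction of Qd left) holds constant through a run. This is the selectivity factor S. The last three readings give 2.31 in maple and 2.51 in larch, so S reads 2.41, with the scatter of those readings. Both runs carry the same Qd, so the place of [Qd] in S is an assumption.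

At the charges of this flask, S gives a Qj share of 36.5%. The plateau totals, 39.3% in maple and 52.4% in larch, interpolate to 44.3%. Taking the reagents at their half-way amounts then moves the share to 38.1%.

The forecast gives 34.5%, 36.5% and 37.5% with Qh ahead, on the ground that the share “depends on Qc rather than on time”. Its early share stands lower than the start share reckoned here.

The flask gives 37.1% at 80 s, 38.1% at 15 min and 38.5% at 4.0 h, with Qh at 27.7% and Qj at 17.4%.

    Qa → Qb (k = 0.00150 s⁻¹)
    Qc + Qb → Qh (k = 0.390 M⁻¹ s⁻¹)
    Qd + Qb → Qj (k = 0.170 M⁻¹ s⁻¹)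
    Qb → Qe (k = 0.0270 s⁻¹)
    Qb → Qf (k = 7.30 × 10⁻⁴ s⁻¹)
    Qd + Qg → Qk (k = 4.10 M⁻¹ s⁻¹)

At 4.0 h this flask holds Qe at 53.5% of the Qa charged, with Qa at 0%. Its two products, counted one Qc per Qh and one Qd per Qj as in the runs, give S of 2.36. For the neighbour flask with 7.20 equiv of Qd, S at the charges gives a start share of 69.7%, and that neighbour flask stands at 70.7% at 80 s.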